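The constants I can read from the dusk and winter runs are a slope and a fade, and I reckon both against catalyst charge times time.

| flask | starting material | free catalyst | remark | time |
|---|---|---|---|---|
| dusk | 0.23 M | 0.16 mM | run made earlier |  |
| winter | 0.23 M | 1.3 mM | run made earlier |  |
| south-east | 0.23 M | 0.25 mM |  | 12 min |
| north-east | 0.23 M | 0.50 mM |  | 12 min |
| west | 0.23 M | 1.0 mM |  | 12 min |
| south-west | 0.23 M | 2.0 mM |  | 12 min |

| run | time / min | target / % |
|---|---|---|
| dusk | 0.500 | 0 |
| dusk | 1.50 | 7.1 |
| dusk | 3.00 | 14.1 |
| dusk | 5.00 | 21.6 |
| dusk | 6.00 | 27.9 |
| dusk | 8.00 | 34.1 |
| winter | 0.667 | 25.0 |
| winter | 1.00 | 36.4 |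
| winter | 2.00 | 69.2 |
| winter | 3.00 | 92.8 |
| winter | 5.00 | 78.9 |
| winter | 8.00 | 60.6 |

(scatter of a reading: 1 percentage point)

- the numbers in the tables scatter with a standard deviation of 1 percentage point
- "hardly changes" means that all values lie within two and a half points (for a concentration: within two and a half percent of the largest)

- [target] at the end for south-east, north-east, west, south-west, in this order
- how the row runs (hardly changes / falls all the way / rises, then falls / rises all the way / falls, then rises)

Winter's target climbs in a straight line, a zero-order rise, and that line reaches the whole charge at 2.89 min. Dusk's line, scaled by its catalyst charge against winter's, gives 2.89 min for the same knee. These are separate runs, so this is a real check.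

I call one fill the catalyst-times-time that makes one charge of target. Past the knee, winter's target falls from 92.8% to 60.6%, a decay of 0.0852 /min. Multiplying that decay by the knee time divides the rate of loss by the rate of making, so time drops out and leaves 0.246. This is the fade per fill, a selectivity factor of my own reckoning, and I assume it follows catalyst as the slope does.

So the curve, drawn against fills, rises with slope one to the knee and then sinks exponentially, still falling at winter's last reading:

fills = catalyst × time / (winter catalyst × knee)
before the knee: target share = fills
past the knee: target share = winter's reading at the knee × exp(−fade × fills passed since that reading)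

South-east reaches 0.798 fills, so I expect 79.8% of the charge. North-east gives 80.9%, west 54.6% and south-west 24.8%. My row rises, then falls.

The forecast says 0.19 M, 0.197 M, 0.133 M, 0.061 M, and rises, then falls, on the ground that “Everything scales with catalyst × time.” At south-west it stands at 26.5% of the charge, above my figure, since it starts its decay from the whole charge and I start mine from winter's reading.

The flasks give 0.181 M, 0.192 M, 0.123 M, 0.0506 M, and rises, then falls. South-west holds 22.0% of the charge, below both estimates.

    catalyst intermediate A ⇌ catalyst intermediate B (K = 2.90, k = 1000 /min)
    starting material + free catalyst → catalyst intermediate A (k = 4600 /M/min)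
    catalyst intermediate B → free catalyst + target (k = 100 /min)
    free catalyst + target → free catalyst + over-reaction product (k = 74.0 /M/min)

South-west shows the fade at work: with the loss of target to over-reaction product taken away, it ends at 0.230 M, not 0.0506 M. From 6.00 min to 12.0 min, south-west passes 3.19 fills, so the fade keeps 45.5% of its target, and the flask keeps 41.1%. South-east's target also owes its level to the time given: at 120 min it stands at 0.0325 M, not 0.181 M. That time is 7.98 fills, where my curve gives 16.8% of the charge and the flask holds 14.1%.

The readings stem from a simulated flask with constants of no real substance, and the scatter is random.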